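Readings and results are simulated for an exercise.

in all of them: impurity 9.9 mM
- Friday's: starting material 1 M; solid reagent 1.2 equiv; free catalyst 1.2 mol%; run made earlier
- Monday's: starting material 1 M; solid reagent 1.2 equiv; free catalyst 5 mol%; run made earlier
- flask: starting material 1.0 M; solid reagent 1.20 equiv; free catalyst 2.5 mol%; time 8.0 min

- Friday's (time / min: target / %): 0.667: 0; 2.00: 0; 4.00: 0; 6.00: 2; 8.00: 1
- Monday's (time / min: target / %): 0.667: 0; 1.33: 1; 2.50: 3; 4.00: 8; 8.00: 18

(readings scatter by 1.5 percentage points)

- as a solid, counted per litre of solution: solid reagent
- at the start none of the solid reagent is in solution

- amber: doubling the solubility of the solid reagent, all else as stated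
- grey: doubling the amount of free catalyst, all else as stated
- blue: doubling the dissolution coefficient of the solid reagent, all else as stated

- the target standing at 8.0 min, as a percentage of the starting material charged
- the change that raises the amount of target at 8.0 min, in percent of the starting material charged most ("none" if none brings more than 2 percentage points) (amber / grey / blue / none)
- amount of target at 8.0 min, in percent of the starting material charged, after blue

At early times both runs read low: after 0.667 min Monday's run stands at 0% and Friday's at 0%. Two chemists argue over what the new flask will do.

Ann compares the last readings. Scaling Monday's 18% by charged catalyst predicts 4.32% for Friday, but Friday reads 1%, with a scatter of 1.5 percentage points. So she lets the impurity bind catalyst one to one. Her quantity is the active catalyst c*, the catalyst charged minus the impurity charged. Friday has 2.10 mM, Monday 40.1 mM, and the flask 15.1 mM. Taking the rate as first order in c*, Friday comes to 0.943%, close to its reading.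

Ben points to the solid reagent, which starts undissolved, and to Monday's lag: 1% at 1.33 min, 8% at 4.00 min. He reads dissolving as the brake, with zero order in catalyst. He expects the flask to repeat Monday's 18%.

My own reckoning follows Ann: the flask gets 6.78%. The forecast gives 7%, names grey as the best change, and puts blue at 8.5%, holding that “Blue only shortens the lag”.

    starting material + free catalyst → free catalyst + intermediate (k = 190 /M/min)
    partner + free catalyst + intermediate → free catalyst + target (k = 9.70 /M²/min)
    solid reagent ⇌ partner, rate k3*(cs3 - [partner]) while solid is left; crystals form when [partner] > cs3 (solubility = 0.670 M, k = 0.0560 /min)
    free catalyst + impurity → spent catalyst (k = 2000 /M/min)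

The flask gives 10.5% at 8.0 min, nearer Ann's figure than Ben's. The best change is amber, worth 9.6 points; blue reaches 18.1%. At 8.00 min the partner, the dissolved solid reagent, is made 1.44 times faster than it is used. Ben's dissolving has its share in this flask: blue gains 7.6 points, about the same as grey's 7.6 points. Ann's c* is 60.4% of the catalyst charged, and the flask holds 60.4% free catalyst.

In the neighbour flask with 0.040 M impurity, the same subtraction gives −15.0 mM, below zero, so c* predicts no free catalyst and 37.5% of the impurity unbound. That flask gives 0% target at 8.00 min, with 0% free catalyst and 38% of the impurity left.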